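In this flask every electrophile that becomes target uses one nucleophile and, as I read the slowing readings, sets free one acid that needs a base of its own, so each turn costs two bases. Electrophile is the limiting reagent, so the balance gives the base surplus S, the free nucleophile plus free base left once the electrophile has become target: S = 0.840 M.

| flask | electrophile | nucleophile | free base | remark | time |
|---|---|---|---|---|---|
| theta | 1.2 M | 1.8 M | 1.44 M | the very flask that is asked about, followed so far |  |
| flask | 1.2 M | 1.80 M | 1.44 M |  | 5.0 min |

- theta (time / s: electrophile / %, target / %): 10.0: 76, 25; 25.0: 60, 43; 40.0: 46, 49; 60.0: 38, 55; 90.0: 28, 68

(each reading ± 2 percentage points)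

- the earlier runs do not show how much of nucleophile is bound; that part of a forecast is a guess

- part of the electrophile that has reacted at 5.0 min
- share of the unused nucleophile that is free and not bound as protonated nucleophile, at 5.0 min

The forecast gives 92% reacted and 38% free, and says of the second: “This share is largely a guess.” I accept its conversion but differ on the share: S is positive and free base is charged above electrophile, so the charge of free base covers the acid of a full conversion, and I expect a free share well above 38%.

The flask gives 94.9% and 63.6%, so the forecast's share is 26 percentage points low. At 5.0 min salt of the base, at 0.800 M, exceeds protonated nucleophile, at 0.255 M.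

    electrophile + nucleophile → acid set free + target (k = 0.0170 M⁻¹ s⁻¹)
    nucleophile + acid set free ⇌ protonated nucleophile, settled at all times (K = 160 M⁻¹)
    acid set free + free base ⇌ salt of the base (K = 810 M⁻¹, k = 0.720 M⁻¹ s⁻¹)
    electrophile + acid set free → side product (k = 0.110 M⁻¹ s⁻¹)

A neighbour flask with 0.36 M free base has S = −0.240 M; at 5.0 min it shows 27.6% free and 7.93% side product, against 3.33% in this flask. This flask is not at rest at 5.0 min. By 50.0 min its free nucleophile and free base sum to 0.970 M, above S. Conversion reaches 100%, target rises from 91.6% to 96.5%, protonated nucleophile falls to 0.174 M, and the free share climbs to 73.0%.

All runs are calculated from invented constants; the scatter is artificial.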